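**Strategy.** The benzo ring of the 2,3-dihydrobenzofuran (C3a, C4, C5, C6, C7, C7a) is a 2,5-disubstituted resorcinol, i.e. a folded 3,5-dioxo chain, and O1–C7a–C3a–C3–C2 is a hidden trans-4,5-diaryl-γ-butyrolactone. The route therefore builds that ring last: an enantiopure lactone carrying a 3-methyl-5-arylpenta-2,4-dienoyl group on its α-carbon (C3a) is doubly deprotonated, the methyl carbon (C7) attacks the lactone carbonyl (C7a), the lactone opens and the ring aromatises in one operation. This forms C7–C7a and the resorcinol while C3, set earlier by a trans-selective conjugate arylation, is untouched. Acid then recloses O1–C2 trans and the benzyl ethers are removed.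

Key step: step 8

**Remarks on the chemistry.**
- The target is taken as the trans (2R,3R) isomer, as read from the SMILES. Ar1 = 4-(benzyloxy)-3-methoxyphenyl; Ar2 = 3,5-bis(benzyloxy)phenyl.
- The C3 label changes from S (lactones 9 and 14) to R (16 to 18) with no change in geometry, because the new benzo ring outranks Ar2.
- Enolates and other anions are described in the Why lines and are not numbered; intermediates that are not isolated are drawn in neutral form. Compound 14 is drawn as the keto form; its C3 epimers and enol are equivalent for step 8.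
- Phosphonate 10 carries the methyl-bearing carbon that becomes C7; a two-carbon phosphonoacetate would give only the cinnamate, which lacks it. Compound 10 is sold as an E/Z mixture; the E isomer is drawn.

**Route**

Step 1
Reactants: 1 4-(benzyloxy)-3-methoxybenzaldehyde; 2 methyl acrylate
Product: 3 methyl 4-Ar1-4-oxobutanoate
Conditions: 3-benzyl-5-(2-hydroxyethyl)-4-methylthiazolium chloride (20 mol%), Et3N (0.5 equiv.), 2 (2 equiv.), DMF, 70 °C
Reagents that add atoms: none
Why: Stetter reaction, in which the thiazolium-derived acyl-anion equivalent of the aldehyde adds 1,4 to the acrylate, while benzoin formation is reversible and drains into the 1,4-dicarbonyl product.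

Step 2
Reactants: 3 methyl 4-Ar1-4-oxobutanoate
Product: 5 (5R)-5-Ar1-oxolan-2-one, via hydroxy ester 4 (not isolated)
Conditions: RuCl[(R,R)-TsDPEN](p-cymene) (1 mol%), HCO2H/Et3N (5:2), 40 °C; then PPTS (cat.), PhMe, 60 °C
Reagents that add atoms: none
Why: Noyori asymmetric transfer hydrogenation of the aryl ketone, where the (R,R) catalyst delivers hydride to the face that gives the (R)-carbinol (the sense known for aryl alkyl ketones), followed by lactonisation of the γ-hydroxy ester under acid too weak to ionise the p-alkoxybenzylic C–O bond.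

Step 3
Reactants: 5 (5R)-5-Ar1-oxolan-2-one
Product: 7 (5R)-5-Ar1-furan-2(5H)-one, via selenide 6 (not isolated)
Conditions: LiN(iPr)2, THF, −78 °C; PhSeBr, −78 °C; then 30% H2O2, CH2Cl2, 0 → 23 °C
Reagents that add atoms: none
Why: α-Selenenylation of the lactone enolate and selenoxide syn-elimination, which can only take a C4 hydrogen and so gives the α,β-butenolide; the oxidation is run without amine base so that the acidic C5–H is not removed and C5 keeps its configuration.

Step 4
Reactants: 7 (5R)-5-Ar1-furan-2(5H)-one; 8 [3,5-bis(benzyloxy)phenyl]boronic acid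
Product: 9 (4S,5R)-4-Ar2-5-Ar1-oxolan-2-one (trans)
Conditions: [Rh(OH)(cod)]2 (2.5 mol%), 8 (2 equiv.), 1,4-dioxane/H2O (10:1), 40 °C
Reagents that add atoms: none
Why: Hayashi–Miyaura 1,4-addition, in which the aryl species of monovalent rhodium inserts the butenolide C=C on the face opposite the C5 aryl group and so sets C4 trans to C5 (4S from 5R); the base-free hydroxo complex keeps the medium near neutral so that C5 is not epimerised through the 2-oxidofuran.

Step 5
Reactants: 1 4-(benzyloxy)-3-methoxybenzaldehyde; 10 ethyl (2E)-4-(diethoxyphosphoryl)-3-methylbut-2-enoate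
Product: 11 ethyl (2E,4E)-5-Ar1-3-methylpenta-2,4-dienoate
Conditions: NaH, THF, 0 °C; then 1, 0 → 23 °C
Reagents that add atoms: none
Why: Vinylogous Horner–Wadsworth–Emmons olefination, in which the γ-phosphonate anion condenses with the aldehyde to form the new C4=C5 bond E while the 2E geometry, with the methyl group cis to the carbonyl, is expected to prevail.

Step 6
Reactants: 11 ethyl (2E,4E)-5-Ar1-3-methylpenta-2,4-dienoate
Product: 12 (2E,4E)-5-Ar1-3-methylpenta-2,4-dienoic acid
Conditions: LiOH·H2O, THF/MeOH/H2O, 50 °C; then 1 M HCl; recrystallisation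
Reagents that add atoms: lithium hydroxide, [Li+].[OH-]
Why: Saponification of the ethyl ester, with crystallisation of the acid expected to remove any 2Z isomer.

Step 7
Reactants: 12 (2E,4E)-5-Ar1-3-methylpenta-2,4-dienoic acid; 9 (4S,5R)-4-Ar2-5-Ar1-oxolan-2-one
Product: 14 (4S,5R)-4-Ar2-5-Ar1-3-[(2E,4E)-5-Ar1-3-methylpenta-2,4-dienoyl]oxolan-2-one, via acid chloride 13 (not isolated)
Conditions: 12: (COCl)2, DMF (cat.), CH2Cl2, 0 → 23 °C, evaporate; 9: LiN(SiMe3)2 (2.1 equiv.), THF, −78 °C; add 13, −78 → −40 °C; AcOH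
Reagents that add atoms: none
Why: C-Acylation (crossed Claisen condensation) of the lithium enolate of the lactone with the acid chloride at low temperature, where the second equivalent of the hindered amide deprotonates the β-keto lactone as it forms and so prevents proton transfer to unreacted enolate and double acylation; the new C3 centre is enolisable and of no consequence.

Step 8
Reactants: 14 (4S,5R)-4-Ar2-5-Ar1-3-[(2E,4E)-5-Ar1-3-methylpenta-2,4-dienoyl]oxolan-2-one
Product: 16 2-[(1R,2R)-1-Ar2-2-Ar1-2-hydroxyethyl]-5-[(E)-2-Ar1-ethenyl]benzene-1,3-diol, via cyclohexenedione 15 (not isolated)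
Conditions: LiN(iPr)2 (3.0 equiv.), THF/DMPU (10:1), −78 → 23 °C (40 °C if needed); then AcOH, −78 °C
Reagents that add atoms: none
Why: Proposed new method: the first equivalent of base removes the C3a–H between the two carbonyls and the second removes a proton from the C7 methyl group, which lies cis to the ketone; the C7 terminus of the resulting extended dienolate then adds to the lactone carbonyl C7a in a 6-exo-trig closure (attack through C5 would need a four-membered ring), either directly or after the lactone enolate has opened to an acylketene. The tetrahedral intermediate expels the ring oxygen as the C2 alkoxide and cyclohexenedione 15 enolises to the resorcinol bis-phenoxide, which makes the sequence irreversible. The closest known reaction type is the base-mediated Claisen cyclisation of 3,5-dioxo esters and of enone–malonate Michael adducts to cyclohexane-1,3-diones and resorcinols, in which a methyl-derived carbanion likewise acylates an ester that sits in an ionised 1,3-dicarbonyl unit. No stereocentre is formed: C3 is β to both carbonyls, not acidic, and keeps the configuration set in step 4, and the C2 carbinol keeps that of the lactone. The selectivity needed is C-acylation by C7 over oxa-Michael closure of the enolate oxygen onto C6 (a dihydropyranone) and over retro-Claisen loss of the dienoyl group; the dianion secures it because the enone has become a dienolate that is no longer a Michael acceptor, the ionised 1,3-dicarbonyl unit is shielded from nucleophiles and the base is non-nucleophilic. Warming with DMPU loosens lithium chelation and allows rotation about C4–C5 so that C7 can reach C7a.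

Step 9
Reactants: 16 2-[(1R,2R)-1-Ar2-2-Ar1-2-hydroxyethyl]-5-[(E)-2-Ar1-ethenyl]benzene-1,3-diol
Product: 17 (2R,3R)-3-Ar2-2-Ar1-6-[(E)-2-Ar1-ethenyl]-2,3-dihydro-1-benzofuran-4-ol
Conditions: TsOH·H2O (10 mol%), CH2Cl2, 0 → 23 °C
Reagents that add atoms: none
Why: Acid-catalysed dehydrative cyclisation (SN1), in which the C2 carbinol ionises to a p-alkoxybenzyl cation that is captured by either of the two equivalent phenols in a five-membered closure anti to the C3 aryl group, and reversible ionisation funnels the material to the trans (2R) ring without touching C3.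

Step 10
Reactants: 17 (2R,3R)-3-Ar2-2-Ar1-6-[(E)-2-Ar1-ethenyl]-2,3-dihydro-1-benzofuran-4-ol
Product: 18 (2R,3R)-3-(3,5-dihydroxyphenyl)-2-(4-hydroxy-3-methoxyphenyl)-6-[(E)-2-(4-hydroxy-3-methoxyphenyl)ethenyl]-2,3-dihydro-1-benzofuran-4-ol (CNP0296800.3)
Conditions: BCl3 (10 equiv.), C6HMe5 (15 equiv.), CH2Cl2, −78 → −40 °C; then H2O
Reagents that add atoms: none
Why: Lewis-acid cleavage of the four aryl benzyl ethers with pentamethylbenzene as a non-basic benzyl-cation scavenger at low temperature, conditions that should spare the aryl methyl ethers, the stilbene double bond and the trans-dihydrobenzofuran (any reversible C2–O ionisation returns to trans).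

**Compound list**

1 | 4-(benzyloxy)-3-methoxybenzaldehyde | O=Cc1ccc(OCc2ccccc2)c(OC)c1 | starting material
2 | methyl acrylate | C=CC(=O)OC | starting material
3 | methyl 4-[4-(benzyloxy)-3-methoxyphenyl]-4-oxobutanoate | COC(=O)CCC(=O)c1ccc(OCc2ccccc2)c(OC)c1 | intermediate
4 | methyl (4R)-4-[4-(benzyloxy)-3-methoxyphenyl]-4-hydroxybutanoate | COC(=O)CC[C@@H](O)c1ccc(OCc2ccccc2)c(OC)c1 | intermediate (not isolated)
5 | (5R)-5-[4-(benzyloxy)-3-methoxyphenyl]oxolan-2-one | O=C1O[C@@H](c2ccc(OCc3ccccc3)c(OC)c2)CC1 | intermediate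
6 | (5R)-5-[4-(benzyloxy)-3-methoxyphenyl]-3-(phenylselanyl)oxolan-2-one, C3 epimers | O=C1O[C@@H](c2ccc(OCc3ccccc3)c(OC)c2)CC1[Se]c1ccccc1 | intermediate (not isolated)
7 | (5R)-5-[4-(benzyloxy)-3-methoxyphenyl]furan-2(5H)-one | O=C1O[C@@H](c2ccc(OCc3ccccc3)c(OC)c2)C=C1 | intermediate
8 | [3,5-bis(benzyloxy)phenyl]boronic acid | OB(O)c1cc(OCc2ccccc2)cc(OCc2ccccc2)c1 | starting material
9 | (4S,5R)-4-[3,5-bis(benzyloxy)phenyl]-5-[4-(benzyloxy)-3-methoxyphenyl]oxolan-2-one (trans) | O=C1O[C@@H](c2ccc(OCc3ccccc3)c(OC)c2)[C@H](c2cc(OCc3ccccc3)cc(OCc3ccccc3)c2)C1 | intermediate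
10 | ethyl (2E)-4-(diethoxyphosphoryl)-3-methylbut-2-enoate (triethyl 3-methyl-4-phosphonocrotonate) | CCOC(=O)/C=C(\C)CP(=O)(OCC)OCC | starting material
11 | ethyl (2E,4E)-5-[4-(benzyloxy)-3-methoxyphenyl]-3-methylpenta-2,4-dienoate | CCOC(=O)/C=C(\C)/C=C/c1ccc(OCc2ccccc2)c(OC)c1 | intermediate
12 | (2E,4E)-5-[4-(benzyloxy)-3-methoxyphenyl]-3-methylpenta-2,4-dienoic acid | OC(=O)/C=C(\C)/C=C/c1ccc(OCc2ccccc2)c(OC)c1 | intermediate
13 | (2E,4E)-5-[4-(benzyloxy)-3-methoxyphenyl]-3-methylpenta-2,4-dienoyl chloride | ClC(=O)/C=C(\C)/C=C/c1ccc(OCc2ccccc2)c(OC)c1 | intermediate (not isolated)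
14 | (4S,5R)-4-[3,5-bis(benzyloxy)phenyl]-5-[4-(benzyloxy)-3-methoxyphenyl]-3-{(2E,4E)-5-[4-(benzyloxy)-3-methoxyphenyl]-3-methylpenta-2,4-dienoyl}oxolan-2-one, C3 epimers and enol | O=C1O[C@@H](c2ccc(OCc3ccccc3)c(OC)c2)[C@H](c2cc(OCc3ccccc3)cc(OCc3ccccc3)c2)C1C(=O)/C=C(\C)/C=C/c1ccc(OCc2ccccc2)c(OC)c1 | intermediate (key-step precursor)
15 | 2-{(1S,2R)-1-[3,5-bis(benzyloxy)phenyl]-2-[4-(benzyloxy)-3-methoxyphenyl]-2-hydroxyethyl}-5-{(E)-2-[4-(benzyloxy)-3-methoxyphenyl]ethenyl}cyclohex-4-ene-1,3-dione (same geometry as 16; the label differs because the ring carbon is sp3) | O=C1CC(/C=C/c2ccc(OCc3ccccc3)c(OC)c2)=CC(=O)C1[C@@H](c1cc(OCc2ccccc2)cc(OCc2ccccc2)c1)[C@@H](O)c1ccc(OCc2ccccc2)c(OC)c1 | intermediate (not isolated)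
16 | 2-{(1R,2R)-1-[3,5-bis(benzyloxy)phenyl]-2-[4-(benzyloxy)-3-methoxyphenyl]-2-hydroxyethyl}-5-{(E)-2-[4-(benzyloxy)-3-methoxyphenyl]ethenyl}benzene-1,3-diol | Oc1cc(/C=C/c2ccc(OCc3ccccc3)c(OC)c2)cc(O)c1[C@@H](c1cc(OCc2ccccc2)cc(OCc2ccccc2)c1)[C@@H](O)c1ccc(OCc2ccccc2)c(OC)c1 | intermediate (key-step product)
17 | (2R,3R)-3-[3,5-bis(benzyloxy)phenyl]-2-[4-(benzyloxy)-3-methoxyphenyl]-6-{(E)-2-[4-(benzyloxy)-3-methoxyphenyl]ethenyl}-2,3-dihydro-1-benzofuran-4-ol | COc1cc(/C=C/c2cc(O)c3c(c2)O[C@@H](c2ccc(OCc4ccccc4)c(OC)c2)[C@@H]3c2cc(OCc4ccccc4)cc(OCc4ccccc4)c2)ccc1OCc1ccccc1 | intermediate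
18 | (2R,3R)-3-(3,5-dihydroxyphenyl)-2-(4-hydroxy-3-methoxyphenyl)-6-[(E)-2-(4-hydroxy-3-methoxyphenyl)ethenyl]-2,3-dihydro-1-benzofuran-4-ol | COc1cc(/C=C/c2cc(O)c3c(c2)O[C@@H](c2ccc(O)c(OC)c2)[C@@H]3c2cc(O)cc(O)c2)ccc1O | target

**Step count and risks**

Total step count: 10. Longest linear sequence: 8 steps (steps 1, 2, 3, 4, 7, 8, 9, 10); steps 5 and 6 form the side branch.

Steps most likely to fail:

1. Step 8. The second deprotonation may be incomplete, or the extended dienolate may fail to acylate the charge-deactivated lactone carbonyl, so that retro-Claisen loss of the dienoyl group or reversible closure through oxygen takes over. The fallback sets out from lactone 9 and returns at 16; it replaces the Claisen ring closure by the classical base-mediated aldol cyclisation of a 2,4,6-triketone. Aldehyde 1 is condensed with acetone (aq. NaOH) to (E)-4-Ar1-but-3-en-2-one F1. Its lithium enolate (LiN(iPr)2, THF, −78 °C, in excess) opens lactone 9 in a crossed Claisen condensation and forms C7–C7a, giving the hydroxy β-diketone (1E,7S,8R)-7-Ar2-1,8-bis(Ar1)-8-hydroxyoct-1-ene-3,5-dione F2. The trianion of F2 (LiN(iPr)2, 3.3 equiv.) is C-acetylated at its terminal carbon C3a with N-methoxy-N-methylacetamide to give the 6-acetyl triketone F3. Aqueous KOH in MeOH then adds the acetyl methyl group to the styryl ketone (C5–C6), and dehydration aromatises the ring to 16.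

2. Step 7. O-Acylation, proton transfer between the enolate and the acidic product, or ketene formation from the acid chloride by loss of its γ-proton may erode the C-acylation. The fallback sets out from ester 11 and lactone 9 and returns at 14; it uses aldol addition and oxidation in place of acylation. Ester 11 is reduced with iBu2AlH (CH2Cl2, −78 °C) to (2E,4E)-5-Ar1-3-methylpenta-2,4-dien-1-ol F4, which MnO2 oxidises to the dienal (2E,4E)-5-Ar1-3-methylpenta-2,4-dienal F5. The lithium enolate of 9 (LiN(SiMe3)2, THF, −78 °C) adds 1,2 to F5 to give the β-hydroxy lactone (4S,5R)-4-Ar2-5-Ar1-3-[(2E,4E)-1-hydroxy-5-Ar1-3-methylpenta-2,4-dien-1-yl]oxolan-2-one F6, with no acidic product to quench the enolate. Dess–Martin oxidation of F6 gives 14.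

3. Step 4. Insertion into the butenolide may be slow, with competing protodeboronation, or enantiomeric purity may erode through reversible removal of the acidic C5 proton before the addition. The fallback sets out from boronic acid 8 and aldehyde 1 and returns at 9; it sets C4 and C5 together by allylboration and needs no butenolide. Suzuki coupling of 8 with vinyl bromide (Pd(PPh3)4, K2CO3, THF/H2O) gives 1,3-bis(benzyloxy)-5-ethenylbenzene F7. Cross-metathesis with allylboronic acid pinacol ester (second-generation Grubbs catalyst, CH2Cl2, 40 °C) gives the (E)-γ-aryl allylboronate F8. Allylboration of aldehyde 1 with F8 is catalysed by the chiral phosphoric acid TRIP (the enantiomer that delivers the (1R)-carbinol; PhMe, −30 °C) and should pass through a chair transition state to the anti homoallylic alcohol (1R,2S)-2-Ar2-1-Ar1-but-3-en-1-ol F9. Hydroboration–oxidation (9-BBN, THF; NaOH, H2O2) gives (1R,2S)-2-Ar2-1-Ar1-butane-1,4-diol F10. TEMPO/PhI(OAc)2 then oxidises the primary alcohol and the derived lactol to the trans-lactone 9.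

Further compounds
F1 | step 8 | (E)-4-[4-(benzyloxy)-3-methoxyphenyl]but-3-en-2-one | CC(=O)/C=C/c1ccc(OCc2ccccc2)c(OC)c1
F2 | step 8 | (1E,7S,8R)-7-[3,5-bis(benzyloxy)phenyl]-1,8-bis[4-(benzyloxy)-3-methoxyphenyl]-8-hydroxyoct-1-ene-3,5-dione | O=C(/C=C/c1ccc(OCc2ccccc2)c(OC)c1)CC(=O)C[C@@H](c1cc(OCc2ccccc2)cc(OCc2ccccc2)c1)[C@@H](O)c1ccc(OCc2ccccc2)c(OC)c1
F3 | step 8 | (1E,7S,8R)-6-acetyl-7-[3,5-bis(benzyloxy)phenyl]-1,8-bis[4-(benzyloxy)-3-methoxyphenyl]-8-hydroxyoct-1-ene-3,5-dione, C6 epimers | CC(=O)C(C(=O)CC(=O)/C=C/c1ccc(OCc2ccccc2)c(OC)c1)[C@@H](c1cc(OCc2ccccc2)cc(OCc2ccccc2)c1)[C@@H](O)c1ccc(OCc2ccccc2)c(OC)c1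
F4 | step 7 | (2E,4E)-5-[4-(benzyloxy)-3-methoxyphenyl]-3-methylpenta-2,4-dien-1-ol | OC/C=C(\C)/C=C/c1ccc(OCc2ccccc2)c(OC)c1
F5 | step 7 | (2E,4E)-5-[4-(benzyloxy)-3-methoxyphenyl]-3-methylpenta-2,4-dienal | O=C/C=C(\C)/C=C/c1ccc(OCc2ccccc2)c(OC)c1
F6 | step 7 | (4S,5R)-4-[3,5-bis(benzyloxy)phenyl]-5-[4-(benzyloxy)-3-methoxyphenyl]-3-{(2E,4E)-1-hydroxy-5-[4-(benzyloxy)-3-methoxyphenyl]-3-methylpenta-2,4-dien-1-yl}oxolan-2-one | O=C1O[C@@H](c2ccc(OCc3ccccc3)c(OC)c2)[C@H](c2cc(OCc3ccccc3)cc(OCc3ccccc3)c2)C1C(O)/C=C(\C)/C=C/c1ccc(OCc2ccccc2)c(OC)c1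
F7 | step 4 | 1,3-bis(benzyloxy)-5-ethenylbenzene | C=Cc1cc(OCc2ccccc2)cc(OCc2ccccc2)c1
F8 | step 4 | 2-{(2E)-3-[3,5-bis(benzyloxy)phenyl]prop-2-en-1-yl}-4,4,5,5-tetramethyl-1,3,2-dioxaborolane | CC1(C)OB(C/C=C/c2cc(OCc3ccccc3)cc(OCc3ccccc3)c2)OC1(C)C
F9 | step 4 | (1R,2S)-2-[3,5-bis(benzyloxy)phenyl]-1-[4-(benzyloxy)-3-methoxyphenyl]but-3-en-1-ol | C=C[C@@H](c1cc(OCc2ccccc2)cc(OCc2ccccc2)c1)[C@@H](O)c1ccc(OCc2ccccc2)c(OC)c1
F10 | step 4 | (1R,2S)-2-[3,5-bis(benzyloxy)phenyl]-1-[4-(benzyloxy)-3-methoxyphenyl]butane-1,4-diol | OCC[C@@H](c1cc(OCc2ccccc2)cc(OCc2ccccc2)c1)[C@@H](O)c1ccc(OCc2ccccc2)c(OC)c1
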